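The constants used here come from no measurement; the flask was simulated.

A flask charged with 1.10 equiv of nucleophile cannot turn its electrophile into target one for one as long as each target spends two nucleophile, one in step 1 and one on the freed acid, since that charge is fewer than those two, and where the target levels off is what to watch.

    electrophile + nucleophile → acid + target + leaving group (k1 = 0.0011 M⁻¹ s⁻¹)
    protonated nucleophile ⇌ nucleophile + acid, settled at all times (K2 = 5.0 × 10⁻¹⁰ M)
    buffer acid ⇌ buffer base + acid, settled at all times (K3 = 4.0 × 10⁻⁷ M)
    electrophile + leaving group → side product (k4 = 6.3 × 10⁻⁴ M⁻¹ s⁻¹)
    nucleophile + leaving group ⇌ idle adduct, settled at all times (K5 = 8.7 M⁻¹)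

electrophile 0.064 M; nucleophile 1.10 equiv; buffer base 3.00 equiv; buffer acid 0.100 equiv; time 20 h

- part of the electrophile that has reacted at 20 h
- pH of the solution at 20 h

- acid is the free proton; pH is minus the decimal logarithm of its molar concentration
- what is said of leaving group includes idle adduct
- run time (flask): 20 h

We build the flask up by hand. With step 1 alone, a second-order reaction on a time scale of 3.95 h, we reckon 87.9% reacted by 20 h.

Now we add the proton balances. Each turnover frees one acid, and because the protonated nucleophile holds its proton far more tightly than the buffer acid does (5.0 × 10⁻¹⁰ M against 4.0 × 10⁻⁷ M), we let that acid land on a second nucleophile, as does the proton of the charged buffer acid. The nucleophile is therefore the limiting reagent, and we expect step 1 to stall near 0.500 of target per electrophile, the stall point: charged nucleophile minus charged buffer acid, divided by two. At that point the proton count makes c(nucleophile) equal c(buffer acid), and multiplying the two balances gives c(acid) = 6.32 × 10⁻⁹ M, which is pH 8.20.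

Next comes step 4. At the stall point the electrophile left and the leaving group made are both 0.0320 M, and step 4 removes one of each, so they stay equal and 1/c falls under a plain second-order law. Running that clock from the start, which is slightly generous, leaves 0.0131 M of electrophile, so we commit to 79.6% reacted.

Last, the idle adduct: K5·c(nucleophile) drops from 0.61 at the start to 0.0264 at the stall, so we neglect it in the tail.

The forecast gave 78% (72% to 84%) and pH 8.1 (7.95 to 8.3), with the nucleophile “largely titrated away at about half conversion”, a little below our figures.

The simulation gives 78.3% reacted and pH 8.15.

In this flask step 1 has done half of its turnover up to the asked time by 1.74 h and step 4 by 7.52 h, which is later, and at 20.0 h the target stands at 50.5% against a stall point of 0.500, with 27.8% of side product beside it. The neighbour flask at 0.016 M has the same equivalents and so the same stall point, but at 20.0 h its target is lower, at 40.7%, with 49.1% of its electrophile still there.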